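**Plan**

- Retrosynthesis first cuts the benzofuran at O1–C2 and at both aryl–alkyne bonds. This gives a 5-ethynyl-dihydrobenzofuran (from the C5 bromide and trimethylsilylacetylene) and 5-iodo-dihydroconiferyl alcohol.
- The dihydrobenzofuran is then cut at C3–C3a by a retro 1,2-aryl shift to a (2S)-chroman-4-one. That flavanone is cut at C2–aryl to 6-bromo-8-methoxychromone and a guaiacyl boronic acid.
- Enabling feature: C3 of the dihydrobenzofuran carries one exocyclic carbon (CH2OH) and sits on aromatic C3a. This is the pattern left when C4a of a chroman-4-one moves from C4 to C3 and C4 leaves the ring as an ester.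
- Forward order: pyranone ring (chromone), C2–aryl bond, contraction of the pyranone to the trans-dihydrofuran, ester to CH2OH, alkynylation at C5, and the benzofuran ring last by coupling and 5-endo-dig annulation.
- Stereochemistry: C2 (S) comes from a chiral pyridine–oxazoline palladium catalyst in the conjugate addition. C3 is relayed from C2 during the aryl shift (trans) and becomes R on reduction only through a change of priorities.

Key step: step 6

Assumption: the t-BuPyOx–palladium catalyst is taken to show the same sense of induction with chromones as with 3-substituted cyclohexenones, so the (R)-ligand should give the (2S)-flavanone. If the opposite sense is found, the (S)-ligand is used with no other change.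

**Route**

Step 1
Reactants: 1 1-(2-hydroxy-3-methoxyphenyl)ethan-1-one
Product: 2 1-(5-bromo-2-hydroxy-3-methoxyphenyl)ethan-1-one
Conditions: NBS, MeCN, 0 °C → rt
Reagents that add atoms: N-bromosuccinimide, O=C1CCC(=O)N1Br
Why: Electrophilic aromatic bromination goes to C5, the only position para to the phenol and meta to the acetyl group, since both ortho positions of the phenol are blocked.

Step 2
Reactants: 2 1-(5-bromo-2-hydroxy-3-methoxyphenyl)ethan-1-one
Product: 4 6-bromo-8-methoxy-4H-chromen-4-one, via enaminone 3 (not isolated)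
Conditions: Me2NCH(OMe)2, toluene, 100 °C; then conc. HCl, CH2Cl2, 40 °C
Reagents that add atoms: N,N-dimethylformamide dimethyl acetal, COC(OC)N(C)C
Why: Condensation of the methyl ketone with the amide acetal, then acid-induced addition–elimination of the phenol with loss of dimethylamine, is the standard enaminone route to 2,3-unsubstituted chromones.

Step 3
Reactants: 5 2-methoxy-4-(4,4,5,5-tetramethyl-1,3,2-dioxaborolan-2-yl)phenol
Product: 6 2-methoxy-4-(4,4,5,5-tetramethyl-1,3,2-dioxaborolan-2-yl)phenyl methanesulfonate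
Conditions: MsCl, Et3N, CH2Cl2, 0 °C
Reagents that add atoms: methanesulfonyl chloride, CS(=O)(=O)Cl
Why: O-Sulfonylation of the phenol leaves the pinacol boronate untouched and installs the electron-withdrawing sulfonate that later makes the guaiacyl ring a poor migrating group.

Step 4
Reactants: 6 2-methoxy-4-(4,4,5,5-tetramethyl-1,3,2-dioxaborolan-2-yl)phenyl methanesulfonate
Product: 7 [3-methoxy-4-(methylsulfonyloxy)phenyl]boronic acid
Conditions: NaIO4, NH4OAc, acetone/H2O, rt
Reagents that add atoms: water, O
Why: Oxidative glycol cleavage of the released pinacol by periodate drives hydrolysis of the boronic ester to the free boronic acid, which transmetalates far more readily than the pinacol ester.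

Step 5
Reactants: 4 6-bromo-8-methoxy-4H-chromen-4-one; 7 [3-methoxy-4-(methylsulfonyloxy)phenyl]boronic acid
Product: 8 (2S)-6-bromo-8-methoxy-2-[3-methoxy-4-(methylsulfonyloxy)phenyl]chroman-4-one
Conditions: Pd(OCOCF3)2 (5 mol %), (R)-t-BuPyOx (6 mol %), NH4PF6 (30 mol %), H2O (5 equiv), ClCH2CH2Cl, 60 °C
Reagents that add atoms: none
Why: In this asymmetric conjugate addition of an arylboronic acid under cationic divalent palladium with a chiral pyridine–oxazoline ligand, the chromone C2=C3 bond inserts into the aryl–palladium bond on the enone face left open by the tert-butyl group, which sets C2 as S, and protonolysis of the palladium enolate closes a cycle that never reaches zerovalent palladium, so the aryl bromide and the sulfonate should survive.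

Step 6
Reactants: 8 (2S)-6-bromo-8-methoxy-2-[3-methoxy-4-(methylsulfonyloxy)phenyl]chroman-4-one
Product: 10 methyl (2S,3S)-5-bromo-7-methoxy-2-[3-methoxy-4-(methylsulfonyloxy)phenyl]-2,3-dihydro-1-benzofuran-3-carboxylate, via enol ether 9 (not isolated)
Conditions: PhI(OAc)2 (1.3 equiv), conc. H2SO4, HC(OMe)3, rt → 45 °C
Reagents that add atoms: trimethyl orthoformate, COC(OC)OC
Why: Acid and trimethyl orthoformate convert the C4 ketone into the 4-methoxy-2H-chromene 9, which the trivalent iodine electrophile attacks at C3 on the face opposite the C2 aryl group; methanol caps C4 as the dimethyl ketal, and aromatic carbon C4a, antiperiplanar to the C3–I bond, then shifts from C4 to C3 with expulsion of iodobenzene, leaving C4 outside the ring as a dimethoxycarbenium ion that loses one methyl group to acetate and ends as the methyl ester. The closest known reaction type is the oxidative ring contraction of flavanones by PhI(OAc)2 or PhI(OH)OTs (earlier Tl(NO3)3) in acidic trimethyl orthoformate to methyl trans-2-aryl-2,3-dihydrobenzofuran-3-carboxylates. The dihydrofuran ring is not made by a fresh exo or endo cyclisation but by contraction of the pyranone through this semipinacol-type 1,2-aryl shift, which forms the C3–C3a bond while the O1–C2 bond stays intact. The new stereocentre C3 is controlled by the resident C2 centre: anti iodination followed by backside entry of C4a places the ester carbon trans to the aryl group, which is also the thermodynamically preferred arrangement of an epimerisable α-aryl ester. The step needs migration of the fused-ring carbon C4a in preference to migration of the C2 aryl group (isoflavone), to simple dehydrogenation (flavone) and to ionisation at C2; C4a is activated by the ring oxygen on the neighbouring carbon C8a, whereas the mesyloxy group makes the guaiacyl ring a poor migrating group and destabilises a benzylic cation at C2, so the (2S) centre should pass through unchanged.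

Step 7
Reactants: 10 methyl (2S,3S)-5-bromo-7-methoxy-2-[3-methoxy-4-(methylsulfonyloxy)phenyl]-2,3-dihydro-1-benzofuran-3-carboxylate
Product: 11 4-[(2S,3R)-5-bromo-3-(hydroxymethyl)-7-methoxy-2,3-dihydro-1-benzofuran-2-yl]-2-methoxyphenyl methanesulfonate
Conditions: i-Bu2AlH, CH2Cl2, −78 → 0 °C; aq. potassium sodium tartrate
Reagents that add atoms: none
Why: Non-basic hydride reduction of the ester at low temperature gives the primary alcohol without touching the aryl bromide or the aryl sulfonate, and it removes the acidifying carbonyl next to C3–H, so the trans C2/C3 relationship is locked before any amine base or heat is applied (the descriptor at C3 changes to R only through the priority rules).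

Step 8
Reactants: 11 4-[(2S,3R)-5-bromo-3-(hydroxymethyl)-7-methoxy-2,3-dihydro-1-benzofuran-2-yl]-2-methoxyphenyl methanesulfonate
Product: 12 4-[(2S,3R)-3-(hydroxymethyl)-7-methoxy-5-[(trimethylsilyl)ethynyl]-2,3-dihydro-1-benzofuran-2-yl]-2-methoxyphenyl methanesulfonate
Conditions: Me3SiC≡CH, PdCl2(PhCN)2 (3 mol %), P(t-Bu)3·HBF4 (6 mol %), CuI (2 mol %), i-Pr2NH, dioxane, rt → 40 °C
Reagents that add atoms: trimethylsilylacetylene, C#C[Si](C)(C)C
Why: In this Sonogashira coupling the unhindered but electron-rich C5–Br bond should add oxidatively to zerovalent palladium carrying the bulky, electron-rich P(t-Bu)3 near room temperature, while the aryl mesylate and the free alcohol are inert.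

Step 9
Reactants: 12 4-[(2S,3R)-3-(hydroxymethyl)-7-methoxy-5-[(trimethylsilyl)ethynyl]-2,3-dihydro-1-benzofuran-2-yl]-2-methoxyphenyl methanesulfonate
Product: 13 4-[(2S,3R)-5-ethynyl-3-(hydroxymethyl)-7-methoxy-2,3-dihydro-1-benzofuran-2-yl]-2-methoxyphenol
Conditions: KOH, MeOH/THF/H2O, 50–60 °C; then aq. NH4Cl
Reagents that add atoms: none
Why: Hydroxide cleaves the aryl sulfonate at sulfur (sulfonate ester hydrolysis) and the alkynylsilane at silicon (protodesilylation) in one operation, and because C3 no longer carries an acidifying group, any reversible opening at C2 through the phenoxide can only reclose under control of the fixed C3 centre to the trans ring.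

Step 10
Reactants: 14 4-(3-hydroxypropyl)-2-methoxyphenol (dihydroconiferyl alcohol)
Product: 15 4-(3-hydroxypropyl)-2-iodo-6-methoxyphenol
Conditions: I2, NaHCO3, THF/H2O, 0 °C → rt
Reagents that add atoms: iodine, II
Why: Electrophilic iodination of the phenoxide takes place at the only free position ortho to the phenolic oxygen, the para position being occupied by the side chain.

Step 11
Reactants: 13 4-[(2S,3R)-5-ethynyl-3-(hydroxymethyl)-7-methoxy-2,3-dihydro-1-benzofuran-2-yl]-2-methoxyphenol; 15 4-(3-hydroxypropyl)-2-iodo-6-methoxyphenol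
Product: 17 4-[(2S,3R)-3-(hydroxymethyl)-5-[5-(3-hydroxypropyl)-7-methoxy-1-benzofuran-2-yl]-7-methoxy-2,3-dihydro-1-benzofuran-2-yl]-2-methoxyphenol, via o-alkynylphenol 16 (not isolated)
Conditions: PdCl2(PPh3)2 (5 mol %), CuI (5 mol %), Et3N, DMF, 60 → 80 °C, Ar
Reagents that add atoms: none
Why: In this domino Sonogashira coupling and heteroannulation, coupling at the C–I bond gives the o-alkynylphenol, whose phenolic oxygen then adds 5-endo-dig to the metal-activated triple bond at the alkyne carbon attached to the dihydrobenzofuran, closing the benzofuran with its C2 bonded to C5 of the dihydrobenzofuran and touching no stereocentre.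

**Compound list**

1 | 1-(2-hydroxy-3-methoxyphenyl)ethan-1-one (2'-hydroxy-3'-methoxyacetophenone) | CC(=O)c1cccc(OC)c1O | starting material
2 | 1-(5-bromo-2-hydroxy-3-methoxyphenyl)ethan-1-one | CC(=O)c1cc(Br)cc(OC)c1O | intermediate
3 | (E)-1-(5-bromo-2-hydroxy-3-methoxyphenyl)-3-(dimethylamino)prop-2-en-1-one | CN(C)/C=C/C(=O)c1cc(Br)cc(OC)c1O | intermediate (not isolated)
4 | 6-bromo-8-methoxy-4H-chromen-4-one | COc1cc(Br)cc2c(=O)ccoc12 | intermediate
5 | 2-methoxy-4-(4,4,5,5-tetramethyl-1,3,2-dioxaborolan-2-yl)phenol | COc1cc(B2OC(C)(C)C(C)(C)O2)ccc1O | starting material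
6 | 2-methoxy-4-(4,4,5,5-tetramethyl-1,3,2-dioxaborolan-2-yl)phenyl methanesulfonate | COc1cc(B2OC(C)(C)C(C)(C)O2)ccc1OS(C)(=O)=O | intermediate
7 | [3-methoxy-4-(methylsulfonyloxy)phenyl]boronic acid | COc1cc(B(O)O)ccc1OS(C)(=O)=O | intermediate
8 | (2S)-6-bromo-8-methoxy-2-[3-methoxy-4-(methylsulfonyloxy)phenyl]chroman-4-one | COc1cc([C@H]2Oc3c(OC)cc(Br)cc3C(=O)C2)ccc1OS(C)(=O)=O | intermediate
9 | (2S)-6-bromo-4,8-dimethoxy-2-[3-methoxy-4-(methylsulfonyloxy)phenyl]-2H-chromene | COc1cc([C@H]2Oc3c(OC)cc(Br)cc3C(OC)=C2)ccc1OS(C)(=O)=O | intermediate (not isolated)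
10 | methyl (2S,3S)-5-bromo-7-methoxy-2-[3-methoxy-4-(methylsulfonyloxy)phenyl]-2,3-dihydro-1-benzofuran-3-carboxylate (trans) | COc1cc([C@H]2Oc3c(OC)cc(Br)cc3[C@@H]2C(=O)OC)ccc1OS(C)(=O)=O | intermediate
11 | 4-[(2S,3R)-5-bromo-3-(hydroxymethyl)-7-methoxy-2,3-dihydro-1-benzofuran-2-yl]-2-methoxyphenyl methanesulfonate | COc1cc([C@H]2Oc3c(OC)cc(Br)cc3[C@@H]2CO)ccc1OS(C)(=O)=O | intermediate
12 | 4-[(2S,3R)-3-(hydroxymethyl)-7-methoxy-5-[(trimethylsilyl)ethynyl]-2,3-dihydro-1-benzofuran-2-yl]-2-methoxyphenyl methanesulfonate | COc1cc([C@H]2Oc3c(OC)cc(C#C[Si](C)(C)C)cc3[C@@H]2CO)ccc1OS(C)(=O)=O | intermediate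
13 | 4-[(2S,3R)-5-ethynyl-3-(hydroxymethyl)-7-methoxy-2,3-dihydro-1-benzofuran-2-yl]-2-methoxyphenol | COc1cc([C@H]2Oc3c(OC)cc(C#C)cc3[C@@H]2CO)ccc1O | intermediate
14 | 4-(3-hydroxypropyl)-2-methoxyphenol (dihydroconiferyl alcohol) | COc1cc(CCCO)ccc1O | starting material
15 | 4-(3-hydroxypropyl)-2-iodo-6-methoxyphenol | COc1cc(CCCO)cc(I)c1O | intermediate
16 | 2-{[(2S,3R)-2-(4-hydroxy-3-methoxyphenyl)-3-(hydroxymethyl)-7-methoxy-2,3-dihydro-1-benzofuran-5-yl]ethynyl}-4-(3-hydroxypropyl)-6-methoxyphenol | COc1cc([C@H]2Oc3c(OC)cc(C#Cc4cc(CCCO)cc(OC)c4O)cc3[C@@H]2CO)ccc1O | intermediate (not isolated)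
17 | 4-[(2S,3R)-3-(hydroxymethyl)-5-[5-(3-hydroxypropyl)-7-methoxy-1-benzofuran-2-yl]-7-methoxy-2,3-dihydro-1-benzofuran-2-yl]-2-methoxyphenol (CNP0308311.1) | COc1cc([C@H]2Oc3c(OC)cc(-c4cc5cc(CCCO)cc(OC)c5o4)cc3[C@@H]2CO)ccc1O | target

**Step count**

Total step count: 11.
Longest linear sequence: 8 steps (1, 2, 5, 6, 7, 8, 9, 11; the branch through steps 3 and 4 is equally long).

**Steps most likely to fail**

1. Step 6. The iodane intermediate may collapse by dehydrogenation to the flavone or by shift of the C2 aryl group instead of C4a, or acid may open the ring at C2 and erode the (2S) centre. The fallback is a Wolff ring contraction, which makes the same C3–C3a bond by migration of the same carbon. It sets out from 8 and returns at 10. Compound 8 is deprotonated at C3 with LiN(SiMe3)2 (THF, −78 °C) and acylated with CF3CO2CH2CF3 to give (2S)-6-bromo-8-methoxy-2-[3-methoxy-4-(methylsulfonyloxy)phenyl]-3-(trifluoroacetyl)chroman-4-one F1. CH3SO2N3 and Et3N in MeCN then transfer the diazo group with loss of the trifluoroacetyl group, giving the 3-diazochroman-4-one F2. Irradiation at 365 nm in MeOH/THF expels dinitrogen and C4a shifts to the carbene carbon C3, giving the ring-contracted ketene F3. Methanol traps this as 10 together with its cis epimer, methyl (2S,3R)-5-bromo-7-methoxy-2-[3-methoxy-4-(methylsulfonyloxy)phenyl]-2,3-dihydro-1-benzofuran-3-carboxylate F4. Catalytic NaOMe in MeOH at 0 °C should equilibrate F4 to the trans ester 10.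

2. Step 5. Facial discrimination may be weak or turnover slow with the 6,8-disubstituted chromone, protodeboronation of 7 may outrun the addition, or the sense of induction may be opposite to that assumed. The fallback builds the racemic flavanone and resolves it. It sets out from 2 and returns at 8. Vanillin is mesylated (MsCl, Et3N, CH2Cl2) to 4-formyl-2-methoxyphenyl methanesulfonate F5. Condensation of F5 with 2 (pyrrolidine, MeOH, 60 °C; aldol condensation then oxa-Michael closure) gives racemic 6-bromo-8-methoxy-2-[3-methoxy-4-(methylsulfonyloxy)phenyl]chroman-4-one F6. Asymmetric transfer hydrogenation run as a kinetic resolution (RuCl(p-cymene)(TsDPEN) of the hand that reduces the (2R)-ketone faster, HCO2H/Et3N, rt, stopped near half conversion) converts the (2R)-enantiomer into the cis-flavan-4-ol, 4-[(2R,4R)-6-bromo-4-hydroxy-8-methoxychroman-2-yl]-2-methoxyphenyl methanesulfonate F7. The unreduced (2S)-ketone 8 is separated by chromatography.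

3. Step 8. Oxidative addition at the electron-rich C5–Br bond may be slow, allowing oligomerisation of the alkyne or hydrodebromination; the later copper-mediated dimerisation of alkyne 13 in step 11 is a related risk. The fallback replaces the alkyne route by a Suzuki–Miyaura coupling. It sets out from 11 and 15 and returns at 17.
   - Sonogashira coupling of 15 with Me3SiC≡CH (PdCl2(PPh3)2, CuI, Et3N, THF) gives 4-(3-hydroxypropyl)-2-methoxy-6-[(trimethylsilyl)ethynyl]phenol F8.
   - Bu4NF in THF at 60 °C desilylates and cyclises F8 to 3-(7-methoxy-1-benzofuran-5-yl)propan-1-ol F9.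
   - TBSCl and imidazole give the silyl ether tert-butyl[3-(7-methoxy-1-benzofuran-5-yl)propoxy]dimethylsilane F10.
   - Iridium-catalysed C–H borylation at the furan C2 ([Ir(OMe)(cod)]2, 4,4'-di-tert-butyl-2,2'-bipyridine, B2pin2, THF, 60 °C) gives the 2-(pinacolboryl)benzofuran F11.
   - Coupling of F11 with bromide 11 (Pd(OAc)2, SPhos, K3PO4, THF/H2O, 60 °C) gives the biaryl mesylate silyl ether F12.
   - Bu4NF removes the silyl group to give the mesylate diol F13.
   - KOH in MeOH/H2O at 50–60 °C cleaves the sulfonate to give 17.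

**Further compounds**

F1 | step 6 | (2S)-6-bromo-8-methoxy-2-[3-methoxy-4-(methylsulfonyloxy)phenyl]-3-(trifluoroacetyl)chroman-4-one (C3 unspecified) | COc1cc([C@H]2Oc3c(OC)cc(Br)cc3C(=O)C2C(=O)C(F)(F)F)ccc1OS(C)(=O)=O
F2 | step 6 | (2R)-6-bromo-3-diazo-8-methoxy-2-[3-methoxy-4-(methylsulfonyloxy)phenyl]chroman-4-one (C2 unchanged in space; the descriptor changes by priority only) | COc1cc([C@H]2Oc3c(OC)cc(Br)cc3C(=O)C2=[N+]=[N-])ccc1OS(C)(=O)=O
F3 | step 6 | {5-bromo-7-methoxy-2-[3-methoxy-4-(methylsulfonyloxy)phenyl]-1-benzofuran-3(2H)-ylidene}methanone (ketene, C2 unchanged in space) | COc1cc([C@H]2Oc3c(OC)cc(Br)cc3C2=C=O)ccc1OS(C)(=O)=O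
F4 | step 6 | methyl (2S,3R)-5-bromo-7-methoxy-2-[3-methoxy-4-(methylsulfonyloxy)phenyl]-2,3-dihydro-1-benzofuran-3-carboxylate (cis) | COc1cc([C@H]2Oc3c(OC)cc(Br)cc3[C@H]2C(=O)OC)ccc1OS(C)(=O)=O
F5 | step 5 | 4-formyl-2-methoxyphenyl methanesulfonate | COc1cc(C=O)ccc1OS(C)(=O)=O
F6 | step 5 | racemic 6-bromo-8-methoxy-2-[3-methoxy-4-(methylsulfonyloxy)phenyl]chroman-4-one | COc1cc(C2Oc3c(OC)cc(Br)cc3C(=O)C2)ccc1OS(C)(=O)=O
F7 | step 5 | 4-[(2R,4R)-6-bromo-4-hydroxy-8-methoxychroman-2-yl]-2-methoxyphenyl methanesulfonate | COc1cc([C@@H]2Oc3c(OC)cc(Br)cc3[C@H](O)C2)ccc1OS(C)(=O)=O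
F8 | step 8 | 4-(3-hydroxypropyl)-2-methoxy-6-[(trimethylsilyl)ethynyl]phenol | COc1cc(CCCO)cc(C#C[Si](C)(C)C)c1O
F9 | step 8 | 3-(7-methoxy-1-benzofuran-5-yl)propan-1-ol | COc1cc(CCCO)cc2ccoc12
F10 | step 8 | tert-butyl[3-(7-methoxy-1-benzofuran-5-yl)propoxy]dimethylsilane | COc1cc(CCCO[Si](C)(C)C(C)(C)C)cc2ccoc12
F11 | step 8 | tert-butyl{3-[7-methoxy-2-(4,4,5,5-tetramethyl-1,3,2-dioxaborolan-2-yl)-1-benzofuran-5-yl]propoxy}dimethylsilane | COc1cc(CCCO[Si](C)(C)C(C)(C)C)cc2cc(B3OC(C)(C)C(C)(C)O3)oc12
F12 | step 8 | 4-[(2S,3R)-5-{5-[3-(tert-butyldimethylsilyloxy)propyl]-7-methoxy-1-benzofuran-2-yl}-3-(hydroxymethyl)-7-methoxy-2,3-dihydro-1-benzofuran-2-yl]-2-methoxyphenyl methanesulfonate | COc1cc([C@H]2Oc3c(OC)cc(-c4cc5cc(CCCO[Si](C)(C)C(C)(C)C)cc(OC)c5o4)cc3[C@@H]2CO)ccc1OS(C)(=O)=O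
F13 | step 8 | 4-[(2S,3R)-3-(hydroxymethyl)-5-[5-(3-hydroxypropyl)-7-methoxy-1-benzofuran-2-yl]-7-methoxy-2,3-dihydro-1-benzofuran-2-yl]-2-methoxyphenyl methanesulfonate | COc1cc([C@H]2Oc3c(OC)cc(-c4cc5cc(CCCO)cc(OC)c5o4)cc3[C@@H]2CO)ccc1OS(C)(=O)=O
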